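**Plan**

1. Atom numbers are those of the target: ring A = C1–C2=C3–C4–C4a–C8a, ring B = C4a–C5–C6=C7–C8(=O)–C8a. The last cut is C6=C7 (sulfoxide elimination), because a ring B unsaturated at both C4a=C8a and C6=C7 would be the keto form of a salicylate.
2. Ring A: C1 is an sp3 carbon that carries CO2Me between the vinylic C2 and the ring-fusion carbon C8a, a β,γ-unsaturated ester, which is the pattern left by a Wolff rearrangement with vinyl shift. The ester carbon is therefore put back between C1 and C2 as the carbonyl of a 7-diazocyclohept-2-enone, and ring A arises by contraction of that seven-membered ring.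
3. The cycloheptenone is cut at C3–C4 and C2–C(O): 1-octadecyne inserted into the C(O)–C4 bond of a cyclopentanone β-keto ester brings in C2=C3 and the C3 chain. The cyclopentanone is cut at C4–C4a and C1–C8a (methyl 4-chloroacetoacetate on a cyclohexenone), and the cyclohexenone at C6–C7 and C4a=C8a (enal plus methyl acetoacetate).
4. Forward order: ring B, a five-membered ring on C4a/C8a, enlargement to seven, contraction to ring A, dehydrogenation of ring B.
5. Stereochemistry: the organocatalyst sets C6; C6 directs C4a (trans addition) and the cis ring closure gives C8a; C4 equilibrates (ester trans to C5); C1 comes from convex-face protonation in the ring contraction; C6 and C7 are flattened at the end.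

Key step: step 8

Remark: atom numbers C1–C8a are kept for the same atoms in all intermediates; C4, which lies α to an ester and γ to the enone from step 5 on, is assumed to equilibrate to the epimer with its ester trans to C5.

**Step 1**
Reactants: 1 octadec-1-ene; 2 (E)-but-2-enal
Product: 3 (E)-nonadec-2-enal
Conditions: second-generation Hoveyda–Grubbs catalyst (2 mol%), 2 (5 equiv), CH2Cl2, 40 °C
Reagents that add atoms: none
Why: Olefin cross-metathesis between a terminal alkene and an excess of the enal, which does not homodimerise readily, should give the (E)-configured 2-enal with loss of propene.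

**Step 2**
Reactants: 3 (E)-nonadec-2-enal; 4 methyl 3-oxobutanoate
Product: 6 methyl (1S,6R)-6-hexadecyl-2-oxocyclohex-3-ene-1-carboxylate, via Michael adduct 5 (not isolated)
Conditions: (S)-2-[diphenyl(trimethylsilyloxy)methyl]pyrrolidine (10 mol%), PhCO2H (10 mol%), toluene, 0 °C to rt; then TsOH·H2O (20 mol%), toluene, 80 °C
Reagents that add atoms: none
Why: Iminium-catalysed asymmetric Michael addition of the β-keto ester to the enal followed by acid-mediated intramolecular aldol condensation (organocatalytic Robinson-type annulation) should build ring B; the diphenyl(silyloxy)methyl group of the catalyst shields one face of the (E)-iminium ion, so C6 is expected as (R) (the enantiomeric catalyst would be taken if the induction ran the other way), and C7 settles trans to the chain.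

**Step 3**
Reactants: 6 methyl (1S,6R)-6-hexadecyl-2-oxocyclohex-3-ene-1-carboxylate
Product: 7 methyl (1S,6R)-6-hexadecyl-2-oxo-1-(phenylsulfanyl)cyclohex-3-ene-1-carboxylate
Conditions: N-(phenylsulfanyl)succinimide (1.1 equiv), Et3N (10 mol%), CH2Cl2, 0 °C to rt
Reagents that add atoms: N-(phenylsulfanyl)succinimide, O=C1CCC(=O)N1Sc1ccccc1
Why: Electrophilic α-sulfenylation of the enolised β-keto ester should place sulfur on C7 trans to the C6 hexadecyl group, which removes the acidic C7–H for the base- and metal-mediated steps that follow and sets sulfur syn to H6 for the final elimination.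

**Step 4**
Reactants: 7 methyl (1S,6R)-6-hexadecyl-2-oxo-1-(phenylsulfanyl)cyclohex-3-ene-1-carboxylate; 8 methyl 4-chloro-3-oxobutanoate
Product: 10 dimethyl (1S,3aR,5S,6R,7aR)-6-hexadecyl-2,4-dioxo-5-(phenylsulfanyl)octahydro-1H-indene-1,5-dicarboxylate, via chloro ketone adduct 9 (not isolated)
Conditions: K2CO3 (2.5 equiv), MeCN, 0 °C to rt
Reagents that add atoms: none
Why: Michael-initiated ring closure (domino Michael addition and intramolecular enolate C-alkylation): the carbanion of 8 should add to C4a anti to the C6 hexadecyl chain (trans-3,5 addition to a 5-substituted cyclohexenone), and the resulting ring B enolate should displace chloride at C8a in a 5-exo-tet closure that can only give the cis-fused hydrindanone, while the ester-bearing carbon (future C4) stays epimerisable and should settle trans to C5.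

**Step 5**
Reactants: 10 dimethyl (1S,3aR,5S,6R,7aR)-6-hexadecyl-2,4-dioxo-5-(phenylsulfanyl)octahydro-1H-indene-1,5-dicarboxylate; 11 octadec-1-yne
Product: 12 dimethyl (2S,3R,4aR,5S,9aR)-3,6-dihexadecyl-1,8-dioxo-2-(phenylsulfanyl)-2,3,4,4a,5,8,9,9a-octahydro-1H-benzo[7]annulene-2,5-dicarboxylate
Conditions: [ReBr(CO)3(thf)]2 (3 mol%), BnNC (6 mol%), toluene, 80 °C
Reagents that add atoms: none
Why: Rhenium-catalysed insertion of a terminal alkyne into the C(O)–C(α) bond of a cyclic β-keto ester (addition of the enol across the alkyne at its internal carbon, closure to a cyclobutenol and retro-aldol opening) should enlarge the five-membered ring by two carbons, placing the hexadecyl-bearing C3 next to C4 and the CH (C2) next to the ketone, with the double bond resting in conjugation with the ketone as in Hagemann's ester and C4 reprotonated trans to C5; the sulfanylated β-keto ester of ring B has no enolisable hydrogen and should not take part.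

**Step 6**
Reactants: 12 dimethyl (2S,3R,4aR,5S,9aR)-3,6-dihexadecyl-1,8-dioxo-2-(phenylsulfanyl)-2,3,4,4a,5,8,9,9a-octahydro-1H-benzo[7]annulene-2,5-dicarboxylate
Product: 13 the (9E)-9-[(dimethylamino)methylidene] derivative of 12 (CH–NMe2 on the methylene between the enone carbonyl and the ring-fusion carbon; all stereocentres as in 12)
Conditions: tert-butoxybis(dimethylamino)methane (1.5 equiv), toluene, 60 °C
Reagents that add atoms: tert-butoxybis(dimethylamino)methane, CN(C)C(OC(C)(C)C)N(C)C
Why: Condensation of an aminal ester with the only CH2 group that stands α to a ketone (future C1; the ring B ketone is flanked by a quaternary carbon and a methine, the enone by a vinylic carbon) should give the enaminone without strong base.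

**Step 7**
Reactants: 13 the (9E)-9-[(dimethylamino)methylidene] derivative of 12
Product: 14 the 9-diazo derivative of 12 (C=N2 in place of the methylene between the enone carbonyl and the ring-fusion carbon; all stereocentres as in 12)
Conditions: TsN3 (1.2 equiv), MeCN, 0 °C to rt
Reagents that add atoms: 4-methylbenzenesulfonyl azide, Cc1ccc(cc1)S(=O)(=O)N=[N+]=[N-]
Why: Diazo transfer to an enaminone (cycloaddition of the sulfonyl azide to the electron-rich C=C and fragmentation of the triazoline) should give the α'-diazo enone under non-basic conditions, so that C8a next to the ring B ketone is not epimerised.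

**Step 8**
Reactants: 14 the 9-diazo derivative of 12
Product: 16 trimethyl (1R,4S,4aR,6R,7S,8aS)-3,6-dihexadecyl-8-oxo-7-(phenylsulfanyl)-1,4,4a,5,6,7,8,8a-octahydronaphthalene-1,4,7-tricarboxylate, via vinylketene 15 (not isolated)
Conditions: hν (365 nm), MeOH/THF (1:1), 0 °C
Reagents that add atoms: methanol, CO
Why: Irradiation expels N2 from the ring-locked s-Z α-diazo ketone with concerted 1,2-shift of the vinylic carbon C2 from the carbonyl carbon to the diazo carbon C1 (photochemical Wolff rearrangement), which turns the seven-membered ring into ring A and leaves the former ring carbonyl as the exocyclic ketene carbon of 15. The closest known reaction type is the Wolff ring contraction of cyclic α-diazo ketones, here in the vinyl-migrating form that gives vinylketenes from α'-diazo enones. Ring A is closed not by a cyclisation but by this 1,2-shift: the C1–C2 bond forms as the C(O)–C2 bond breaks, so the ring contracts from seven to six members with the C2=C3 double bond kept in place. Methanol adds to the ketene and the resulting dienol is protonated at its α-carbon C1, which gives the β,γ-unsaturated ester under kinetic control. The new stereocentre C1 is controlled by the cis-fused bicycle: the proton should arrive on the convex face, anti to the C8a–C8 bond, so that the ester ends up cis to C8 as in the target, while C4, C4a and C8a are not touched under the neutral conditions. The step needs the Wolff shift instead of other carbene reactions (secured by the cyclic s-Z diazo ketone and direct photolysis without metal), α- instead of γ-protonation (secured by cold, neutral methanol) and the facial selectivity just described; 365 nm light is not absorbed by the aryl sulfide.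

**Step 9**
Reactants: 16 trimethyl (1R,4S,4aR,6R,7S,8aS)-3,6-dihexadecyl-8-oxo-7-(phenylsulfanyl)-1,4,4a,5,6,7,8,8a-octahydronaphthalene-1,4,7-tricarboxylate
Product: 18 trimethyl (1R,4S,4aR,8aS)-3,6-dihexadecyl-8-oxo-1,4,4a,5,8,8a-hexahydronaphthalene-1,4,7-tricarboxylate, via sulfoxide 17 (not isolated)
Conditions: mCPBA (1.0 equiv), CH2Cl2, −78 °C; then toluene, 60 °C
Reagents that add atoms: none
Why: Chemoselective oxidation of the sulfide at low temperature and thermal syn-elimination of benzenesulfenic acid from the α-sulfinyl β-keto ester (sulfoxide pyrolysis) should give the C6=C7 double bond regiospecifically, since the only β-hydrogen is the one on C6 and it is syn to sulfur, under neutral conditions that spare the β,γ-unsaturated esters, the cis ring fusion and a product that base would aromatise by retro-Michael cleavage.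

**Compound list**

1 | octadec-1-ene | CCCCCCCCCCCCCCCCC=C | starting material
2 | (E)-but-2-enal | C/C=C/C=O | starting material
3 | (E)-nonadec-2-enal | CCCCCCCCCCCCCCCC/C=C/C=O | intermediate
4 | methyl 3-oxobutanoate | CC(=O)CC(=O)OC | starting material
5 | methyl (3R)-2-acetyl-3-(2-oxoethyl)nonadecanoate (C2 epimers) | CCCCCCCCCCCCCCCC[C@H](CC=O)C(C(C)=O)C(=O)OC | intermediate
6 | methyl (1S,6R)-6-hexadecyl-2-oxocyclohex-3-ene-1-carboxylate | O=C1C=CC[C@@H](CCCCCCCCCCCCCCCC)[C@@H]1C(=O)OC | intermediate
7 | methyl (1S,6R)-6-hexadecyl-2-oxo-1-(phenylsulfanyl)cyclohex-3-ene-1-carboxylate | O=C1C=CC[C@@H](CCCCCCCCCCCCCCCC)[C@@]1(Sc2ccccc2)C(=O)OC | intermediate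
8 | methyl 4-chloro-3-oxobutanoate | COC(=O)CC(=O)CCl | starting material
9 | methyl (1S,2R,4R)-4-(4-chloro-1-methoxy-1,3-dioxobutan-2-yl)-2-hexadecyl-6-oxo-1-(phenylsulfanyl)cyclohexane-1-carboxylate (side-chain epimers) | COC(=O)C(C(=O)CCl)[C@H]1CC(=O)[C@](Sc2ccccc2)(C(=O)OC)[C@H](CCCCCCCCCCCCCCCC)C1 | intermediate
10 | dimethyl (1S,3aR,5S,6R,7aR)-6-hexadecyl-2,4-dioxo-5-(phenylsulfanyl)octahydro-1H-indene-1,5-dicarboxylate | COC(=O)[C@@H]1C(=O)C[C@H]2C(=O)[C@](Sc3ccccc3)(C(=O)OC)[C@H](CCCCCCCCCCCCCCCC)C[C@@H]12 | intermediate
11 | octadec-1-yne | CCCCCCCCCCCCCCCCC#C | starting material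
12 | dimethyl (2S,3R,4aR,5S,9aR)-3,6-dihexadecyl-1,8-dioxo-2-(phenylsulfanyl)-2,3,4,4a,5,8,9,9a-octahydro-1H-benzo[7]annulene-2,5-dicarboxylate | COC(=O)[C@@H]1C(CCCCCCCCCCCCCCCC)=CC(=O)C[C@H]2C(=O)[C@](Sc3ccccc3)(C(=O)OC)[C@H](CCCCCCCCCCCCCCCC)C[C@@H]12 | intermediate
13 | (9E)-9-[(dimethylamino)methylidene] derivative of 12 | COC(=O)[C@@H]1C(CCCCCCCCCCCCCCCC)=CC(=O)/C(=C/N(C)C)[C@H]2C(=O)[C@](Sc3ccccc3)(C(=O)OC)[C@H](CCCCCCCCCCCCCCCC)C[C@@H]12 | intermediate
14 | 9-diazo derivative of 12 | COC(=O)[C@@H]1C(CCCCCCCCCCCCCCCC)=CC(=O)C(=[N+]=[N-])[C@H]2C(=O)[C@](Sc3ccccc3)(C(=O)OC)[C@H](CCCCCCCCCCCCCCCC)C[C@@H]12 | intermediate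
15 | dimethyl (4S,4aR,6R,7S,8aS)-3,6-dihexadecyl-8-oxo-1-(oxomethylidene)-7-(phenylsulfanyl)-1,4,4a,5,6,7,8,8a-octahydronaphthalene-4,7-dicarboxylate (vinylketene) | COC(=O)[C@@H]1C(CCCCCCCCCCCCCCCC)=CC(=C=O)[C@H]2C(=O)[C@](Sc3ccccc3)(C(=O)OC)[C@H](CCCCCCCCCCCCCCCC)C[C@@H]12 | intermediate
16 | trimethyl (1R,4S,4aR,6R,7S,8aS)-3,6-dihexadecyl-8-oxo-7-(phenylsulfanyl)-1,4,4a,5,6,7,8,8a-octahydronaphthalene-1,4,7-tricarboxylate | CCCCCCCCCCCCCCCCC1=C[C@@H](C(=O)OC)[C@H]2C(=O)[C@](Sc3ccccc3)(C(=O)OC)[C@H](CCCCCCCCCCCCCCCC)C[C@H]2[C@@H]1C(=O)OC | intermediate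
17 | S-oxide of 16 (sulfoxide, both configurations at sulfur) | CCCCCCCCCCCCCCCCC1=C[C@@H](C(=O)OC)[C@H]2C(=O)[C@](S(=O)c3ccccc3)(C(=O)OC)[C@H](CCCCCCCCCCCCCCCC)C[C@H]2[C@@H]1C(=O)OC | intermediate
18 | trimethyl (1R,4S,4aR,8aS)-3,6-dihexadecyl-8-oxo-1,4,4a,5,8,8a-hexahydronaphthalene-1,4,7-tricarboxylate | CCCCCCCCCCCCCCCCC1=C[C@@H](C(=O)OC)[C@H]2C(=O)C(C(=O)OC)=C(CCCCCCCCCCCCCCCC)C[C@H]2[C@@H]1C(=O)OC | target

**Step count and risks**

Total step count: 9. Longest linear sequence: 9 steps (1 to 18).

The three steps most likely to fail:

Step 5 (two-carbon ring enlargement). The rhenium catalyst may be slowed by coordination to the thioether, the reaction may stop after C-alkenylation, or the new double bond may drift out of conjugation with the ketone. The fallback sets out from 10 and 11 and comes back at 12. In(OTf)3-catalysed Conia-ene-type addition of the β-keto ester to the alkyne should give the α-(octadec-1-en-2-yl) β-keto ester F1. Irradiation through Pyrex should then bring about the photochemical 1,3-acyl shift of this β,γ-unsaturated ketone to the ring-enlarged keto ester F2 (double bond C3=C4). A catalytic amount of Et3N should move the double bond into conjugation with the ketone and so give 12.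

Step 8 (key step). Protonation of the dienol at C3 (giving the conjugated ester), protonation from the concave face, or photochemical C–S cleavage next to the ring B ketone may compete with the wanted course. The fallback sets out from 14 and comes back at 16. Aqueous HBr in Et2O at 0 °C should turn the diazo ketone into the α-bromo ketone F3 with loss of nitrogen. NaOMe in MeOH at 0 °C should then effect a quasi-Favorskii (semibenzilic) ring contraction: methoxide adds to the ketone, whose other α-carbon is vinylic and cannot form a cyclopropanone, and C2 shifts to C1 with inversion as bromide leaves. Since this shift is stereospecific, the bromide epimer that leads to 16 would be enriched beforehand by halide exchange with LiBr.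

Step 4 (cyclopentannulation). Under carbonate the chloroacetoacetate may self-condense or be O-alkylated, the conjugate addition next to the quaternary centre may be slow, or facial control at C4a may be incomplete. The fallback sets out from 7 and 8 and comes back at 10. Silylation of 8 (TMSCl, Et3N) should give methyl (Z)-4-chloro-3-(trimethylsilyloxy)but-2-enoate F4. Its TiCl4-promoted Mukaiyama–Michael addition to 7 at −78 °C should give the open-chain adduct 9, now isolated, and DBU in THF should close the five-membered ring by intramolecular alkylation to give 10.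

**Further compounds**

F1 | step 5 | dimethyl (3aR,5S,6R,7aR)-6-hexadecyl-1-(octadec-1-en-2-yl)-2,4-dioxo-5-(phenylsulfanyl)octahydro-1H-indene-1,5-dicarboxylate (alkenyl group on C1 trans to C7) | COC(=O)[C@@]1(C(=C)CCCCCCCCCCCCCCCC)C(=O)C[C@H]2C(=O)[C@](Sc3ccccc3)(C(=O)OC)[C@H](CCCCCCCCCCCCCCCC)C[C@@H]12
F2 | step 5 | double-bond isomer of 12 with the ring double bond between the ester-bearing carbon and the hexadecyl-bearing carbon and a CH2 next to the ketone | COC(=O)C1=C(CCCCCCCCCCCCCCCC)CC(=O)C[C@H]2C(=O)[C@](Sc3ccccc3)(C(=O)OC)[C@H](CCCCCCCCCCCCCCCC)C[C@@H]12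
F3 | step 8 | 9-bromo derivative of 12 (bromine in place of the diazo group of 14, both epimers at that carbon) | COC(=O)[C@@H]1C(CCCCCCCCCCCCCCCC)=CC(=O)C(Br)[C@H]2C(=O)[C@](Sc3ccccc3)(C(=O)OC)[C@H](CCCCCCCCCCCCCCCC)C[C@@H]12
F4 | step 4 | methyl (Z)-4-chloro-3-(trimethylsilyloxy)but-2-enoate | COC(=O)/C=C(/CCl)O[Si](C)(C)C
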